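## Retrosynthetic overview

1. The epoxy ester and the C9 protecting group come off last: target ⇐ 8-hydroxy-9-(2-naphthylmethoxy) germacranolide + (2S,3R)-2,3-dimethyloxirane-2-carboxylic acid (from tiglyl alcohol by Sharpless epoxidation).
2. Key disconnection C8–C9, closing the ten-membered ring last: the enal-acetal carbon C9 is made nucleophilic (γ-alkoxyallylchromium from CrCl2/Me3SiI) and adds to the C8 aldehyde, so two carbonyl carbons are joined. This step is meant to set C8, C9, the O8/O9 differentiation and the Z C1=C10 olefin.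
3. The five-membered α-methylene lactone is formed first: boron aldol of an itaconyl thiazolidinethione with a (Z)-enal (C6–C7; sets C6, C7), lactonisation, then reduction of the thioimide to the C8 aldehyde.
4. The open-chain enal acetal ⇐ Brown allylation of a (Z)-enal (C3), cross-metathesis with methacrolein (C9, C10), all from but-2-yn-1-ol.

Convention and assumptions: germacrane numbering is used for locants (C1=C10, C4=C5, C6–O–C12 lactone, C11=C13). (−)-B-Allyldiisopinocampheylborane solution and (E)-2-methylbut-2-en-1-ol are taken as commercial. The aldol sense is assigned by analogy with Evans oxazolidinone boron aldols, and the outcome of the key step is a prediction, not a precedent.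

## Route

Step 1
Reactants: 1 but-2-yn-1-ol
Product: 3 (Z)-3-iodobut-2-en-1-ol, via sodium vinylalanate 2 (not isolated)
Conditions: NaAlH2(OCH2CH2OCH3)2 (1.5 equiv), THF, 0 °C to rt; then I2, −78 °C to 0 °C
Reagents that add atoms: iodine, II
Why: Alkoxide-directed trans-hydroalumination of the propargylic alcohol places Al on C3 cis to CH2O, and iodinolysis with retention fixes the Z geometry that becomes the C4=C5 olefin.

Step 2
Reactants: 3 (Z)-3-iodobut-2-en-1-ol
Product: 4 (Z)-triethyl[(3-iodobut-2-en-1-yl)oxy]silane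
Conditions: Et3SiCl, imidazole, CH2Cl2, 0 °C
Reagents that add atoms: chlorotriethylsilane, CC[Si](Cl)(CC)CC
Why: Standard silylation of a primary alcohol; the TES ether is later oxidised directly to the aldehyde.

Step 3
Reactants: 4 (Z)-triethyl[(3-iodobut-2-en-1-yl)oxy]silane
Product: 6 (Z)-2-methyl-4-(triethylsilyloxy)but-2-enal, via vinyllithium 5 (not isolated)
Conditions: t-BuLi (2.1 equiv), Et2O, −78 °C; DMF, −78 to 0 °C; H2O
Reagents that add atoms: N,N-dimethylformamide, CN(C)C=O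
Why: Lithium–iodine exchange and formylation of the vinyllithium both proceed with retention, giving the Z enal (C3 aldehyde cis to C6).

Step 4
Reactants: 6 (Z)-2-methyl-4-(triethylsilyloxy)but-2-enal
Product: 8 (4S,5Z)-5-methyl-7-(triethylsilyloxy)hepta-1,5-dien-4-ol, via diisopinocampheylborinate 7 (not isolated)
Conditions: (−)-Ipc2B(allyl) (from (+)-α-pinene, 1 M in pentane), Et2O, −78 °C; then HOCH2CH2NH2, rt
Reagents that add atoms: (−)-B-allyldiisopinocampheylborane, C=CCB([C@@H]1C[C@@H]2C[C@H]([C@H]1C)C2(C)C)[C@@H]1C[C@@H]2C[C@H]([C@H]1C)C2(C)C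
Why: Brown allylboration through a chair transition state attacks the Si face of the aldehyde (as with benzaldehyde, which gives the S alcohol), setting C3 as S.

Step 5
Reactants: 8 (4S,5Z)-5-methyl-7-(triethylsilyloxy)hepta-1,5-dien-4-ol
Product: 9 (4S,5Z)-5-methyl-7-(triethylsilyloxy)hepta-1,5-dien-4-yl acetate
Conditions: Ac2O, pyridine, DMAP (cat.), CH2Cl2, 0 °C to rt
Reagents that add atoms: acetic anhydride, CC(=O)OC(C)=O
Why: Acylation installs the C3 acetate of the target at the outset; every later step is chosen to tolerate it.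

Step 6
Reactants: 9 (4S,5Z)-5-methyl-7-(triethylsilyloxy)hepta-1,5-dien-4-yl acetate, 10 methacrolein
Product: 11 (2E,5S,6Z)-5-acetoxy-2,6-dimethyl-8-(triethylsilyloxy)octa-2,6-dienal
Conditions: 10 (5 equiv), second-generation Hoveyda–Grubbs catalyst RuCl2(H2IMes)(=CH-C6H4-2-OiPr) (5 mol%), CH2Cl2, 40 °C
Reagents that add atoms: none
Why: Olefin cross-metathesis of the terminal alkene with methacrolein gives the E enal (the trisubstituted Z olefin is inert); the E geometry does not matter because it is erased in the allylmetal of step 15.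

Step 7
Reactants: 12 naphthalen-2-ylmethanol
Product: 13 trimethyl(naphthalen-2-ylmethoxy)silane
Conditions: (Me3Si)2NH (0.6 equiv), Me3SiCl (cat.), CH2Cl2, rt
Reagents that add atoms: hexamethyldisilazane, C[Si](C)(C)N[Si](C)(C)C
Why: Routine O-silylation provides the alkoxysilane needed for Noyori acetalisation.

Step 8
Reactants: 11 (2E,5S,6Z)-5-acetoxy-2,6-dimethyl-8-(triethylsilyloxy)octa-2,6-dienal, 13 trimethyl(naphthalen-2-ylmethoxy)silane
Product: 14 (2E,5S,6Z)-5-acetoxy-2,6-dimethyl-8-(triethylsilyloxy)octa-2,6-dienal bis(naphthalen-2-ylmethyl) acetal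
Conditions: 13 (2.2 equiv), Me3SiOTf (5 mol%), CH2Cl2, −78 °C; pyridine quench
Reagents that add atoms: none
Why: Noyori acetalisation converts the enal into the benzyl-type α,β-unsaturated acetal under aprotic conditions without olefin migration; the naphthylmethyl group later serves as the DDQ-removable C9 protecting group.

Step 9
Reactants: 14 (2E,5S,6Z)-5-acetoxy-2,6-dimethyl-8-(triethylsilyloxy)octa-2,6-dienal bis(naphthalen-2-ylmethyl) acetal
Product: 16 (2Z,4S,6E)-4-acetoxy-3,7-dimethyl-8,8-bis(naphthalen-2-ylmethoxy)octa-2,6-dienal, via alkoxysulfonium chloride 15 (not isolated)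
Conditions: (COCl)2, DMSO, CH2Cl2, −78 to −40 °C; Et3N, −78 to 0 °C
Reagents that add atoms: none
Why: Swern conditions oxidise a primary TES ether directly to the aldehyde (desilylation and oxidation in one operation), giving the Z enal at C6 without acid.

Step 10
Reactants: 17 (S)-4-benzylthiazolidine-2-thione, 18 itaconic anhydride
Product: 20 4-[(S)-4-benzyl-2-thioxothiazolidin-3-yl]-2-methylidene-4-oxobutanoic acid, via lithium thiazolidinethionide 19 (not isolated)
Conditions: n-BuLi, THF, −78 °C; 18, −78 °C; 1 M HCl work-up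
Reagents that add atoms: none
Why: N-Acylation by ring opening of the anhydride at its non-conjugated, more electrophilic carbonyl; low temperature avoids base isomerisation to the citraconyl system.

Step 11
Reactants: 20 4-[(S)-4-benzyl-2-thioxothiazolidin-3-yl]-2-methylidene-4-oxobutanoic acid
Product: 21 methyl 4-[(S)-4-benzyl-2-thioxothiazolidin-3-yl]-2-methylidene-4-oxobutanoate
Conditions: Me3SiCHN2, PhMe/MeOH (4:1), 0 °C
Reagents that add atoms: (trimethylsilyl)diazomethane, C[Si](C)(C)C=[N+]=[N-]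
Why: Neutral methyl esterification of the acrylic acid leaves the acidic itaconyl CH2 and the thioimide untouched.

Step 12
Reactants: 21 methyl 4-[(S)-4-benzyl-2-thioxothiazolidin-3-yl]-2-methylidene-4-oxobutanoate, 16 (2Z,4S,6E)-4-acetoxy-3,7-dimethyl-8,8-bis(naphthalen-2-ylmethoxy)octa-2,6-dienal
Product: 24 methyl (3S,4R,5Z,7S,9E)-7-acetoxy-3-[(S)-4-benzyl-2-thioxothiazolidine-3-carbonyl]-4-hydroxy-6,10-dimethyl-2-methylidene-11,11-bis(naphthalen-2-ylmethoxy)undeca-5,9-dienoate, via Z-dibutylboron enolate 22 (not isolated), via dibutylboron aldolate 23 (not isolated)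
Conditions: Bu2BOTf, iPr2NEt, CH2Cl2, 0 °C; 16, −78 to −20 °C; pH 7 buffer/MeOH
Reagents that add atoms: none
Why: Evans-type syn aldol of the Z boron enolate through a Zimmerman–Traxler chair, with the (S)-auxiliary directing the face, forms C6–C7 and sets C6 (R) and C7 (S); the non-Lewis-acidic boron enolate spares the acetal.

Step 13
Reactants: 24 methyl (3S,4R,5Z,7S,9E)-7-acetoxy-3-[(S)-4-benzyl-2-thioxothiazolidine-3-carbonyl]-4-hydroxy-6,10-dimethyl-2-methylidene-11,11-bis(naphthalen-2-ylmethoxy)undeca-5,9-dienoate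
Product: 25 (S)-4-benzyl-3-{(2R,3S)-2-[(1Z,3S,5E)-3-acetoxy-2,6-dimethyl-7,7-bis(naphthalen-2-ylmethoxy)hepta-1,5-dien-1-yl]-4-methylidene-5-oxooxolane-3-carbonyl}thiazolidine-2-thione
Conditions: PPTS (10 mol%), 4 Å MS, CH2Cl2, 35 °C
Reagents that add atoms: none
Why: Acid-catalysed lactonisation of the γ-hydroxy acrylate gives the trans α-methylene-γ-butyrolactone; the sieves take up methanol so the acetal is not exchanged.

Step 14
Reactants: 25 (S)-4-benzyl-3-{(2R,3S)-2-[(1Z,3S,5E)-3-acetoxy-2,6-dimethyl-7,7-bis(naphthalen-2-ylmethoxy)hepta-1,5-dien-1-yl]-4-methylidene-5-oxooxolane-3-carbonyl}thiazolidine-2-thione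
Product: 26 (2R,3S)-2-[(1Z,3S,5E)-3-acetoxy-2,6-dimethyl-7,7-bis(naphthalen-2-ylmethoxy)hepta-1,5-dien-1-yl]-4-methylidene-5-oxooxolane-3-carbaldehyde
Conditions: LiAlH(OtBu)3 (1.1 equiv), THF, −78 to −40 °C; aq. Rochelle salt; crude used at once
Reagents that add atoms: none
Why: Partial reduction of the highly activated N-acylthiazolidinethione to the aldehyde by a bulky, mild hydride that leaves lactone, acetate and acetal alone; the epimerisable C7 centre already has the more stable trans arrangement.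

Step 15
Reactants: 26 (2R,3S)-2-[(1Z,3S,5E)-3-acetoxy-2,6-dimethyl-7,7-bis(naphthalen-2-ylmethoxy)hepta-1,5-dien-1-yl]-4-methylidene-5-oxooxolane-3-carbaldehyde
Product: 29 (3S,6R,7R,8S,9R,1(10)Z,4Z)-3-acetoxy-8-hydroxy-9-(naphthalen-2-ylmethoxy)germacra-1(10),4,11(13)-trien-12,6-olide, via allylic iodide 27 (not isolated), via allylchromium dichloride 28 (not isolated)
Conditions: CrCl2 (6 equiv), THF, −30 °C; 26 and Me3SiI (1.2 equiv) added by syringe pump over 8 h (final 1 mM); H2O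
Reagents that add atoms: none
Why: Proposed new method: Me3SiI ionises the α,β-unsaturated acetal and CrCl2 reduces the resulting γ-alkoxyallylic iodide to a γ-alkoxyallylchromium (Takai's reductive umpolung of enal acetals, known intermolecularly for acrolein acetals, where it gives anti 1,2-diol monoethers), so the former enal carbon C9 attacks the C8 aldehyde at its oxygen-bearing terminus through a chair transition state with the C9 ether equatorial (anti C8/C9), the ring-forming C2 substituent axial (Z C1=C10) and Felkin-type delivery anti to the C7–C11 bond (8S,9R), closing the ten-membered ring; the closest precedents are that intermolecular reaction and Nozaki–Hiyama–Kishi and Marshall macrocyclisations of allylmetals onto aldehydes.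

Step 16
Reactants: 30 (E)-2-methylbut-2-en-1-ol
Product: 31 [(2R,3R)-2,3-dimethyloxiran-2-yl]methanol
Conditions: Ti(OiPr)4 (5 mol%), D-(−)-diisopropyl tartrate (6 mol%), t-BuOOH, 4 Å MS, CH2Cl2, −20 °C
Reagents that add atoms: tert-butyl hydroperoxide, CC(C)(C)OO
Why: Sharpless asymmetric epoxidation; the D-(−)-tartrate delivers oxygen to the face that gives the (2R,3R) epoxy alcohol (L-(+)-tartrate gives 2S,3S, as with geraniol).

Step 17
Reactants: 31 [(2R,3R)-2,3-dimethyloxiran-2-yl]methanol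
Product: 32 (2S,3R)-2,3-dimethyloxirane-2-carboxylic acid
Conditions: TEMPO (cat.), PhI(OAc)2, MeCN/H2O (1:1), 0 °C to rt
Reagents that add atoms: water, O
Why: TEMPO/PhI(OAc)2 oxidation takes the primary alcohol to the acid via the aldehyde hydrate without touching the epoxide; the C2 descriptor changes from R to S only through CIP priorities.

Step 18
Reactants: 29 (3S,6R,7R,8S,9R,1(10)Z,4Z)-3-acetoxy-8-hydroxy-9-(naphthalen-2-ylmethoxy)germacra-1(10),4,11(13)-trien-12,6-olide, 32 (2S,3R)-2,3-dimethyloxirane-2-carboxylic acid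
Product: 34 (3S,6R,7S,8S,9R,1(10)Z,4Z)-3-acetoxy-8-[(2S,3R)-2,3-dimethyloxirane-2-carbonyloxy]-9-(naphthalen-2-ylmethoxy)germacra-1(10),4,11(13)-trien-12,6-olide, via mixed anhydride 33 (not isolated)
Conditions: 32 (3 equiv), 2,4,6-Cl3C6H2COCl, Et3N, THF, rt; then 29, DMAP, PhMe, 40 °C
Reagents that add atoms: none
Why: Yamaguchi esterification acylates the only free hydroxyl (C8) with retention at all stereocentres; the C7 descriptor returns to S only through CIP priorities.

Step 19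
Reactants: 34 (3S,6R,7S,8S,9R,1(10)Z,4Z)-3-acetoxy-8-[(2S,3R)-2,3-dimethyloxirane-2-carbonyloxy]-9-(naphthalen-2-ylmethoxy)germacra-1(10),4,11(13)-trien-12,6-olide
Product: 35 (3S,6R,7S,8S,9R,1(10)Z,4Z)-3-acetoxy-8-[(2S,3R)-2,3-dimethyloxirane-2-carbonyloxy]-9-hydroxygermacra-1(10),4,11(13)-trien-12,6-olide (CNP0299903.2)
Conditions: DDQ, CH2Cl2/pH 7 phosphate buffer (10:1), 0 °C to rt
Reagents that add atoms: none
Why: Oxidative cleavage of the 2-naphthylmethyl ether by DDQ under buffered conditions frees the C9 hydroxyl without affecting the epoxide, acetate, α-methylene lactone or olefins.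

## Compound list

1 | but-2-yn-1-ol | CC#CCO | starting material
2 | sodium 2,2-bis(2-methoxyethoxy)-3-methyl-2,5-dihydro-1,2-oxaaluminol-2-uide (cyclic vinylalanate, not isolated) | CC1=CCO[Al-]1(OCCOC)OCCOC.[Na+] | intermediate
3 | (Z)-3-iodobut-2-en-1-ol | C/C(I)=C/CO | intermediate
4 | (Z)-triethyl[(3-iodobut-2-en-1-yl)oxy]silane | C/C(I)=C/CO[Si](CC)(CC)CC | intermediate
5 | (E)-[4-(triethylsilyloxy)but-2-en-2-yl]lithium (not isolated) | C/C([Li])=C/CO[Si](CC)(CC)CC | intermediate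
6 | (Z)-2-methyl-4-(triethylsilyloxy)but-2-enal | C/C(C=O)=C/CO[Si](CC)(CC)CC | intermediate
7 | (4S,5Z)-5-methyl-7-(triethylsilyloxy)hepta-1,5-dien-4-yl diisopinocampheylborinate (not isolated) | C=CC[C@H](OB([C@@H]1C[C@@H]2C[C@H]([C@H]1C)C2(C)C)[C@@H]1C[C@@H]2C[C@H]([C@H]1C)C2(C)C)/C(C)=C\CO[Si](CC)(CC)CC | intermediate
8 | (4S,5Z)-5-methyl-7-(triethylsilyloxy)hepta-1,5-dien-4-ol | C=CC[C@H](O)/C(C)=C\CO[Si](CC)(CC)CC | intermediate
9 | (4S,5Z)-5-methyl-7-(triethylsilyloxy)hepta-1,5-dien-4-yl acetate | C=CC[C@H](OC(C)=O)/C(C)=C\CO[Si](CC)(CC)CC | intermediate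
10 | methacrolein (2-methylprop-2-enal) | C=C(C)C=O | starting material
11 | (2E,5S,6Z)-5-acetoxy-2,6-dimethyl-8-(triethylsilyloxy)octa-2,6-dienal | O=C/C(C)=C/C[C@H](OC(C)=O)/C(C)=C\CO[Si](CC)(CC)CC | intermediate
12 | naphthalen-2-ylmethanol | OCc1ccc2ccccc2c1 | starting material
13 | trimethyl(naphthalen-2-ylmethoxy)silane | C[Si](C)(C)OCc1ccc2ccccc2c1 | intermediate
14 | (2E,5S,6Z)-5-acetoxy-2,6-dimethyl-8-(triethylsilyloxy)octa-2,6-dienal bis(naphthalen-2-ylmethyl) acetal | C(OCc1ccc2ccccc2c1)(OCc1ccc2ccccc2c1)/C(C)=C/C[C@H](OC(C)=O)/C(C)=C\CO[Si](CC)(CC)CC | intermediate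
15 | dimethyl alkoxysulfonium chloride of the C6 oxygen (not isolated) | C(OCc1ccc2ccccc2c1)(OCc1ccc2ccccc2c1)/C(C)=C/C[C@H](OC(C)=O)/C(C)=C\CO[S+](C)C.[Cl-] | intermediate
16 | (2Z,4S,6E)-4-acetoxy-3,7-dimethyl-8,8-bis(naphthalen-2-ylmethoxy)octa-2,6-dienal | C(OCc1ccc2ccccc2c1)(OCc1ccc2ccccc2c1)/C(C)=C/C[C@H](OC(C)=O)/C(C)=C\C=O | intermediate
17 | (S)-4-benzylthiazolidine-2-thione | S=C1N[C@@H](Cc2ccccc2)CS1 | starting material
18 | itaconic anhydride (3-methylidenedihydrofuran-2,5-dione) | C=C1CC(=O)OC1=O | starting material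
19 | lithium (S)-4-benzyl-2-thioxothiazolidin-3-ide (not isolated) | [Li+].S=C1[N-][C@@H](Cc2ccccc2)CS1 | intermediate
20 | 4-[(S)-4-benzyl-2-thioxothiazolidin-3-yl]-2-methylidene-4-oxobutanoic acid | OC(=O)C(=C)CC(=O)N1[C@@H](Cc2ccccc2)CSC1=S | intermediate
21 | methyl 4-[(S)-4-benzyl-2-thioxothiazolidin-3-yl]-2-methylidene-4-oxobutanoate | COC(=O)C(=C)CC(=O)N1[C@@H](Cc2ccccc2)CSC1=S | intermediate
22 | Z-dibutylboron enolate of 21 (not isolated) | COC(=O)C(=C)/C=C(\OB(CCCC)CCCC)N1[C@@H](Cc2ccccc2)CSC1=S | intermediate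
23 | dibutylboron aldolate of 24 (not isolated) | C(OCc1ccc2ccccc2c1)(OCc1ccc2ccccc2c1)/C(C)=C/C[C@H](OC(C)=O)/C(C)=C\[C@@H](OB(CCCC)CCCC)[C@H](C(=C)C(=O)OC)C(=O)N1[C@@H](Cc2ccccc2)CSC1=S | intermediate
24 | methyl (3S,4R,5Z,7S,9E)-7-acetoxy-3-[(S)-4-benzyl-2-thioxothiazolidine-3-carbonyl]-4-hydroxy-6,10-dimethyl-2-methylidene-11,11-bis(naphthalen-2-ylmethoxy)undeca-5,9-dienoate | C(OCc1ccc2ccccc2c1)(OCc1ccc2ccccc2c1)/C(C)=C/C[C@H](OC(C)=O)/C(C)=C\[C@@H](O)[C@H](C(=C)C(=O)OC)C(=O)N1[C@@H](Cc2ccccc2)CSC1=S | intermediate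
25 | (S)-4-benzyl-3-{(2R,3S)-2-[(1Z,3S,5E)-3-acetoxy-2,6-dimethyl-7,7-bis(naphthalen-2-ylmethoxy)hepta-1,5-dien-1-yl]-4-methylidene-5-oxooxolane-3-carbonyl}thiazolidine-2-thione | C(OCc1ccc2ccccc2c1)(OCc1ccc2ccccc2c1)/C(C)=C/C[C@H](OC(C)=O)/C(C)=C\[C@H]1OC(=O)C(=C)[C@@H]1C(=O)N1[C@@H](Cc2ccccc2)CSC1=S | intermediate
26 | (2R,3S)-2-[(1Z,3S,5E)-3-acetoxy-2,6-dimethyl-7,7-bis(naphthalen-2-ylmethoxy)hepta-1,5-dien-1-yl]-4-methylidene-5-oxooxolane-3-carbaldehyde | C(OCc1ccc2ccccc2c1)(OCc1ccc2ccccc2c1)/C(C)=C/C[C@H](OC(C)=O)/C(C)=C\[C@H]1OC(=O)C(=C)[C@@H]1C=O | intermediate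
27 | γ-(naphthalen-2-ylmethoxy)allylic iodide at C1 (C9=C10 enol ether, C1 epimers, not isolated) | c1ccc2cc(CO/C=C(\C)C(I)C[C@H](OC(C)=O)/C(C)=C\[C@H]3OC(=O)C(=C)[C@@H]3C=O)ccc2c1 | intermediate
28 | γ-(naphthalen-2-ylmethoxy)allylchromium dichloride (trivalent chromium at C1, not isolated) | c1ccc2cc(CO/C=C(\C)C([Cr](Cl)Cl)C[C@H](OC(C)=O)/C(C)=C\[C@H]3OC(=O)C(=C)[C@@H]3C=O)ccc2c1 | intermediate
29 | (3S,6R,7R,8S,9R,1(10)Z,4Z)-3-acetoxy-8-hydroxy-9-(naphthalen-2-ylmethoxy)germacra-1(10),4,11(13)-trien-12,6-olide | C=C1C(=O)O[C@@H]2/C=C(/C)[C@@H](OC(C)=O)C/C=C(/C)[C@@H](OCc3ccc4ccccc4c3)[C@@H](O)[C@@H]12 | intermediate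
30 | (E)-2-methylbut-2-en-1-ol (tiglyl alcohol) | C/C=C(\C)CO | starting material
31 | [(2R,3R)-2,3-dimethyloxiran-2-yl]methanol | OC[C@@]1(C)O[C@@H]1C | intermediate
32 | (2S,3R)-2,3-dimethyloxirane-2-carboxylic acid | OC(=O)[C@@]1(C)O[C@@H]1C | intermediate
33 | (2S,3R)-2,3-dimethyloxirane-2-carboxylic 2,4,6-trichlorobenzoic anhydride (not isolated) | O=C(OC(=O)[C@@]1(C)O[C@@H]1C)c1c(Cl)cc(Cl)cc1Cl | intermediate
34 | (3S,6R,7S,8S,9R,1(10)Z,4Z)-3-acetoxy-8-[(2S,3R)-2,3-dimethyloxirane-2-carbonyloxy]-9-(naphthalen-2-ylmethoxy)germacra-1(10),4,11(13)-trien-12,6-olide | C=C1C(=O)O[C@@H]2/C=C(/C)[C@@H](OC(C)=O)C/C=C(/C)[C@@H](OCc3ccc4ccccc4c3)[C@@H](OC(=O)[C@@]5(C)O[C@@H]5C)[C@@H]12 | intermediate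
35 | (3S,6R,7S,8S,9R,1(10)Z,4Z)-3-acetoxy-8-[(2S,3R)-2,3-dimethyloxirane-2-carbonyloxy]-9-hydroxygermacra-1(10),4,11(13)-trien-12,6-olide (CNP0299903.2) | C=C1C(=O)O[C@@H]2/C=C(/C)[C@@H](OC(C)=O)C/C=C(/C)[C@@H](O)[C@@H](OC(=O)[C@@]3(C)O[C@@H]3C)[C@@H]12 | target

## Step count and risks

Total steps: 19. Longest linear sequence: 14 (steps 1–6, 8, 9, 12–15, 18, 19).

Steps most likely to fail:

**Step 15 (chromium-mediated ring closure).** The intramolecular form is unprecedented; the likeliest failure is closure through a boat-like or anti-Felkin arrangement that delivers the wrong C8 configuration. The fallback sets out from 26 and sets C8 by ketone reduction instead of in the C–C bond-forming event. The same CrCl2/Me3SiI closure then gives (3S,6R,7R,8R,9R,1(10)Z,4Z)-3-acetoxy-8-hydroxy-9-(naphthalen-2-ylmethoxy)germacra-1(10),4,11(13)-trien-12,6-olide F1. This is oxidised with Dess–Martin periodinane (NaHCO3, CH2Cl2) to (3S,6R,7S,9R,1(10)Z,4Z)-3-acetoxy-9-(naphthalen-2-ylmethoxy)-8-oxogermacra-1(10),4,11(13)-trien-12,6-olide F2. Reduction with Zn(BH4)2 (Et2O, −78 °C), under chelation between the ketone and the C9 ether oxygen, gives the anti alcohol, and the route is rejoined at 29.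

**Step 12 (aldol of the itaconyl thioimide).** The doubly activated CH2 may isomerise to the conjugated imide, or the extended enolate may react sluggishly. The fallback sets out from 16 and builds C6–C7 together with the lactone by a chromium-catalysed 2-(alkoxycarbonyl)allylation instead of an enolate aldol. (Triethylsilyloxy)acetaldehyde and methyl acrylate (DABCO) give methyl 3-hydroxy-2-methylidene-4-(triethylsilyloxy)butanoate F3. NBS/Me2S converts it to methyl (Z)-2-(bromomethyl)-4-(triethylsilyloxy)but-2-enoate F4. F4 is added to 16 with CrCl2 (10 mol%), Mn powder, Me3SiCl and a Nakada-type carbazole bis(oxazoline) ligand (the enantiomer that delivers the 6R carbinol), with acidic work-up to lactonise. This gives (4R,5R)-5-[(1Z,3S,5E)-3-acetoxy-2,6-dimethyl-7,7-bis(naphthalen-2-ylmethoxy)hepta-1,5-dien-1-yl]-3-methylidene-4-[(triethylsilyloxy)methyl]oxolan-2-one F5. Direct Swern oxidation of its TES ether (as in step 9) rejoins the route at 26; if the cis lactone forms, a trace of DBU at the aldehyde stage equilibrates C7 to the more stable trans arrangement.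

**Step 14 (thioimide to the labile β-formyl α-methylene lactone).** Over-reduction, conjugate reduction or isomerisation of the aldehyde are the concerns. The fallback sets out from 25 and changes the acyl derivative and the hydride source. MeNHOMe·HCl and imidazole (CH2Cl2, rt) give (2R,3S)-2-[(1Z,3S,5E)-3-acetoxy-2,6-dimethyl-7,7-bis(naphthalen-2-ylmethoxy)hepta-1,5-dien-1-yl]-N-methoxy-N-methyl-4-methylidene-5-oxooxolane-3-carboxamide F6. Cp2Zr(H)Cl (THF, rt, minutes) reduces it to the aldehyde in the presence of the lactone and acetate, rejoining the route at 26, which is used at once in step 15.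

Further compounds
F1 | step 15 | (3S,6R,7R,8R,9R,1(10)Z,4Z)-3-acetoxy-8-hydroxy-9-(naphthalen-2-ylmethoxy)germacra-1(10),4,11(13)-trien-12,6-olide | C=C1C(=O)O[C@@H]2/C=C(/C)[C@@H](OC(C)=O)C/C=C(/C)[C@@H](OCc3ccc4ccccc4c3)[C@H](O)[C@@H]12
F2 | step 15 | (3S,6R,7S,9R,1(10)Z,4Z)-3-acetoxy-9-(naphthalen-2-ylmethoxy)-8-oxogermacra-1(10),4,11(13)-trien-12,6-olide | C=C1C(=O)O[C@@H]2/C=C(/C)[C@@H](OC(C)=O)C/C=C(/C)[C@@H](OCc3ccc4ccccc4c3)C(=O)[C@@H]12
F3 | step 12 | methyl 3-hydroxy-2-methylidene-4-(triethylsilyloxy)butanoate | COC(=O)C(=C)C(O)CO[Si](CC)(CC)CC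
F4 | step 12 | methyl (Z)-2-(bromomethyl)-4-(triethylsilyloxy)but-2-enoate | COC(=O)/C(CBr)=C/CO[Si](CC)(CC)CC
F5 | step 12 | (4R,5R)-5-[(1Z,3S,5E)-3-acetoxy-2,6-dimethyl-7,7-bis(naphthalen-2-ylmethoxy)hepta-1,5-dien-1-yl]-3-methylidene-4-[(triethylsilyloxy)methyl]oxolan-2-one | C(OCc1ccc2ccccc2c1)(OCc1ccc2ccccc2c1)/C(C)=C/C[C@H](OC(C)=O)/C(C)=C\[C@H]1OC(=O)C(=C)[C@@H]1CO[Si](CC)(CC)CC
F6 | step 14 | (2R,3S)-2-[(1Z,3S,5E)-3-acetoxy-2,6-dimethyl-7,7-bis(naphthalen-2-ylmethoxy)hepta-1,5-dien-1-yl]-N-methoxy-N-methyl-4-methylidene-5-oxooxolane-3-carboxamide | C(OCc1ccc2ccccc2c1)(OCc1ccc2ccccc2c1)/C(C)=C/C[C@H](OC(C)=O)/C(C)=C\[C@H]1OC(=O)C(=C)[C@@H]1C(=O)N(C)OC
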